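The chroman half is cut across its dihydropyran ring (ring C, chroman numbering) at C3–C4 and O1–C8a. This exploits two features: benzylic C4 and ring-A carbon C8a sit 1,3 to each other, and the only stereocenter, C2, lies inside the O1–C2–C3 unit, which can be brought into the route as an enantiopure aryl oxirane. In the key step the Grignard reagent of a 2-bromobenzyl bromide (C8a–Br, C6–Br, 5,7-OBn) opens the (R)-oxirane at CH2 (C4–C3), and the released alkoxide is O-arylated at C8a by copper catalysis in the same flask (O1–C8a): a formal [3+3] annulation to the (2S)-6-bromochroman. Negishi coupling with a 3-iodoflavone and hydrogenolysis follow.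

Key step: step 6

Remark: the biaryl axis between flavone C3 and chroman C6 carries no descriptor in the target and is assumed to be configurationally labile in the free polyphenol, so rotamers of 19 about this axis are carried on together.

Step 1
Reactants: 1 2,5-dibromo-1,3-difluorobenzene
Product: 3 3,6-dibromo-2,4-difluorobenzaldehyde, via aryllithium 2 (not isolated)
Conditions: LiN(iPr)2, THF, −78 °C; then DMF, −78 → −20 °C; aq. HCl
Reagents that add atoms: N,N-dimethylformamide, CN(C)C=O
Why: Directed ortho-metalation followed by formylation: the two equivalent ring hydrogens each lie between F and Br and are the most acidic sites, so the amide base should deprotonate there at −78 °C without halogen–lithium exchange, and DMF should trap the aryllithium to give a single aldehyde.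

Step 2
Reactants: 3 3,6-dibromo-2,4-difluorobenzaldehyde
Product: 4 2,4-bis(benzyloxy)-3,6-dibromobenzaldehyde
Conditions: BnOH (2.2 equiv), K2CO3, DMF, 60 °C
Reagents that add atoms: benzyl alcohol, OCc1ccccc1
Why: Two-fold nucleophilic aromatic substitution (SNAr): both fluorides are ortho or para to the formyl group and should be displaced by benzyloxide far faster than either bromide, which places the two benzyl ethers on either side of the future C6 bromide.

Step 3
Reactants: 4 2,4-bis(benzyloxy)-3,6-dibromobenzaldehyde
Product: 5 [2,4-bis(benzyloxy)-3,6-dibromophenyl]methanol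
Conditions: NaBH4, THF/MeOH, 0 °C
Reagents that add atoms: none
Why: Borohydride reduction of an aromatic aldehyde to the benzylic alcohol, which leaves aryl bromides and benzyl ethers untouched.

Step 4
Reactants: 5 [2,4-bis(benzyloxy)-3,6-dibromophenyl]methanol
Product: 6 1,3-bis(benzyloxy)-2,5-dibromo-4-(bromomethyl)benzene
Conditions: PBr3 (0.4 equiv), CH2Cl2, 0 °C; used without chromatography
Reagents that add atoms: phosphorus tribromide, BrP(Br)Br
Why: Conversion of a benzylic alcohol into the bromide through its phosphite ester (SN2-type displacement by bromide), fast at 0 °C for this electron-rich benzylic position, so the labile product should be obtained cleanly and used at once.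

Step 5
Reactants: 7 1-[4-(benzyloxy)phenyl]-2-bromoethan-1-one
Product: 9 (2R)-2-[4-(benzyloxy)phenyl]oxirane, via bromohydrin 8 (not isolated)
Conditions: (R)-2-methyl-CBS-oxazaborolidine (10 mol%), BH3·SMe2, THF, 0 °C; then 2 M aq. NaOH, rt; product filtered through basic alumina
Reagents that add atoms: none
Why: CBS reduction in which the aryl group acts as the large substituent, so the (R)-catalyst should deliver hydride to the face that gives the (R)-bromohydrin, and the base-induced intramolecular Williamson closure at CH2 leaves that center untouched.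

Step 6
Reactants: 6 1,3-bis(benzyloxy)-2,5-dibromo-4-(bromomethyl)benzene; 9 (2R)-2-[4-(benzyloxy)phenyl]oxirane
Product: 12 (2S)-5,7-bis(benzyloxy)-2-[4-(benzyloxy)phenyl]-6-bromo-3,4-dihydro-2H-chromene, via benzylic Grignard reagent 10 (not isolated), via bromomagnesium alkoxide 11 (not isolated)
Conditions: Mg, Et2O, 0 °C (slow addition of 6); then 9, CuI (10 mol%), THF, −40 → 0 °C; then Cs2CO3, 3,4,7,8-tetramethyl-1,10-phenanthroline (20 mol%), toluene (ethers distilled off), 110 °C, one flask
Reagents that add atoms: none
Why: Magnesium should insert into the benzylic C–Br bond of 6 much faster than into either aryl C–Br bond, and under monovalent-copper catalysis the benzyl nucleophile 10 should open oxirane 9 by SN2 attack at its unsubstituted CH2 carbon, which forms the C4–C3 bond and releases the C2 oxygen as alkoxide 11; after addition of Cs2CO3 and the phenanthroline ligand the copper alkoxide should undergo intramolecular Ullmann-type O-arylation at the C8a–Br bond, which forms the O1–C8a bond. The closest known reaction types are the copper-catalysed Grignard opening of terminal aryl oxiranes and the copper-catalysed intramolecular etherification of aryl bromides with secondary alcohols to chromans, here run one after the other without isolating the alcohol. The only ring closed is the dihydropyran ring C, by attack of the tethered oxygen on the ipso carbon C8a in a six-membered exo-type C–O closure. No stereocenter is created: C2 comes from 9, no bond to it is made or broken in either event, and the (R)-oxirane therefore maps onto the (2S)-chroman (the descriptor changes only through the CIP priorities). The step needs attack at CH2 and not at the benzylic carbon of the electron-rich oxirane, which the soft copper-mediated SN2 pathway at low temperature should favour, and it needs O-arylation at C8a and not at C6, which is secured because only the C8a bromide is within reach of the three-carbon tether while the C6 bromide is para to it and flanked by two benzyloxy groups.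

Step 7
Reactants: 13 apigenin (5,7-dihydroxy-2-(4-hydroxyphenyl)-4H-chromen-4-one)
Product: 14 5,7-bis(benzyloxy)-2-[4-(benzyloxy)phenyl]-4H-chromen-4-one
Conditions: BnBr (4 equiv), K2CO3, DMF, 80 °C
Reagents that add atoms: benzyl bromide, BrCc1ccccc1
Why: Williamson etherification of all three phenols, with excess reagent and heating to overcome the hydrogen bond of the 5-OH to the carbonyl.

Step 8
Reactants: 14 5,7-bis(benzyloxy)-2-[4-(benzyloxy)phenyl]-4H-chromen-4-one
Product: 16 5,7-bis(benzyloxy)-2-[4-(benzyloxy)phenyl]-3-iodo-4H-chromen-4-one, via 3-lithioflavone 15 (not isolated)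
Conditions: LiN(iPr)2 (1.2 equiv), THF, −78 °C; then I2, −78 °C
Reagents that add atoms: iodine, [I][I]
Why: Carbonyl-directed lithiation of the chromone C3–H followed by an iodine quench, which should be regiospecific for C3 and leave the electron-rich ring A untouched, provided the 3-lithio species is trapped at −78 °C before it can ring-open.

Step 9
Reactants: 12 (2S)-5,7-bis(benzyloxy)-2-[4-(benzyloxy)phenyl]-6-bromo-3,4-dihydro-2H-chromene; 16 5,7-bis(benzyloxy)-2-[4-(benzyloxy)phenyl]-3-iodo-4H-chromen-4-one
Product: 19 5,7-bis(benzyloxy)-3-{(2S)-5,7-bis(benzyloxy)-2-[4-(benzyloxy)phenyl]-3,4-dihydro-2H-chromen-6-yl}-2-[4-(benzyloxy)phenyl]-4H-chromen-4-one, via aryllithium 17 (not isolated), via arylzinc chloride 18 (not isolated)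
Conditions: n-BuLi, THF, −78 °C; ZnCl2, −78 °C → rt; then 16, Pd2(dba)3 (2.5 mol%), RuPhos ligand (10 mol%), THF/NMP, 70 °C
Reagents that add atoms: none
Why: Negishi coupling: bromine–lithium exchange at the only C–Br bond and transmetalation to zinc give a nucleophile that tolerates the chromone carbonyl, and oxidative addition of zerovalent palladium into the C3–I bond followed by reductive elimination from the bulky biarylphosphine complex should form the tetra-ortho-substituted biaryl bond without touching the remote C2 center.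

Step 10
Reactants: 19 5,7-bis(benzyloxy)-3-{(2S)-5,7-bis(benzyloxy)-2-[4-(benzyloxy)phenyl]-3,4-dihydro-2H-chromen-6-yl}-2-[4-(benzyloxy)phenyl]-4H-chromen-4-one
Product: 20 5,7-dihydroxy-3-[(2S)-5,7-dihydroxy-2-(4-hydroxyphenyl)-3,4-dihydro-2H-chromen-6-yl]-2-(4-hydroxyphenyl)-4H-chromen-4-one
Conditions: H2 (1 atm), Pd(OH)2/C, THF/MeOH, rt
Reagents that add atoms: none
Why: Catalytic hydrogenolysis of the six benzyl ethers, under neutral conditions in which the tetrasubstituted conjugated C2=C3 bond of the 3-arylchromone and the benzylic C2–O1 bond of the chroman should react much more slowly, so the (2S) center is retained.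

Compound list
1 | 2,5-dibromo-1,3-difluorobenzene | Fc1cc(Br)cc(F)c1Br | starting material
2 | (3,6-dibromo-2,4-difluorophenyl)lithium | [Li]c1c(F)c(Br)c(F)cc1Br | intermediate
3 | 3,6-dibromo-2,4-difluorobenzaldehyde | O=Cc1c(F)c(Br)c(F)cc1Br | intermediate
4 | 2,4-bis(benzyloxy)-3,6-dibromobenzaldehyde | O=Cc1c(OCc2ccccc2)c(Br)c(OCc2ccccc2)cc1Br | intermediate
5 | [2,4-bis(benzyloxy)-3,6-dibromophenyl]methanol | OCc1c(OCc2ccccc2)c(Br)c(OCc2ccccc2)cc1Br | intermediate
6 | 1,3-bis(benzyloxy)-2,5-dibromo-4-(bromomethyl)benzene | BrCc1c(OCc2ccccc2)c(Br)c(OCc2ccccc2)cc1Br | intermediate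
7 | 1-[4-(benzyloxy)phenyl]-2-bromoethan-1-one | O=C(CBr)c1ccc(OCc2ccccc2)cc1 | starting material
8 | (1R)-1-[4-(benzyloxy)phenyl]-2-bromoethan-1-ol | BrC[C@H](O)c1ccc(OCc2ccccc2)cc1 | intermediate
9 | (2R)-2-[4-(benzyloxy)phenyl]oxirane | C1[C@H](O1)c1ccc(OCc2ccccc2)cc1 | intermediate
10 | [2,4-bis(benzyloxy)-3,6-dibromobenzyl]magnesium bromide | Br[Mg]Cc1c(OCc2ccccc2)c(Br)c(OCc2ccccc2)cc1Br | intermediate
11 | bromomagnesium (1S)-3-[2,4-bis(benzyloxy)-3,6-dibromophenyl]-1-[4-(benzyloxy)phenyl]propan-1-olate | Brc1cc(OCc2ccccc2)c(Br)c(OCc2ccccc2)c1CC[C@@H](c1ccc(OCc2ccccc2)cc1)O[Mg]Br | intermediate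
12 | (2S)-5,7-bis(benzyloxy)-2-[4-(benzyloxy)phenyl]-6-bromo-3,4-dihydro-2H-chromene | Brc1c(OCc2ccccc2)cc3c(c1OCc1ccccc1)CC[C@@H](c1ccc(OCc2ccccc2)cc1)O3 | intermediate
13 | apigenin (5,7-dihydroxy-2-(4-hydroxyphenyl)-4H-chromen-4-one) | O=c1cc(-c2ccc(O)cc2)oc2cc(O)cc(O)c12 | starting material
14 | 5,7-bis(benzyloxy)-2-[4-(benzyloxy)phenyl]-4H-chromen-4-one | O=c1cc(-c2ccc(OCc3ccccc3)cc2)oc2cc(OCc3ccccc3)cc(OCc3ccccc3)c12 | intermediate
15 | {5,7-bis(benzyloxy)-2-[4-(benzyloxy)phenyl]-4-oxo-4H-chromen-3-yl}lithium | [Li]c1c(-c2ccc(OCc3ccccc3)cc2)oc2cc(OCc3ccccc3)cc(OCc3ccccc3)c2c1=O | intermediate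
16 | 5,7-bis(benzyloxy)-2-[4-(benzyloxy)phenyl]-3-iodo-4H-chromen-4-one | O=c1c(I)c(-c2ccc(OCc3ccccc3)cc2)oc2cc(OCc3ccccc3)cc(OCc3ccccc3)c12 | intermediate
17 | {(2S)-5,7-bis(benzyloxy)-2-[4-(benzyloxy)phenyl]-3,4-dihydro-2H-chromen-6-yl}lithium | [Li]c1c(OCc2ccccc2)cc3c(c1OCc1ccccc1)CC[C@@H](c1ccc(OCc2ccccc2)cc1)O3 | intermediate
18 | {(2S)-5,7-bis(benzyloxy)-2-[4-(benzyloxy)phenyl]-3,4-dihydro-2H-chromen-6-yl}zinc chloride | Cl[Zn]c1c(OCc2ccccc2)cc3c(c1OCc1ccccc1)CC[C@@H](c1ccc(OCc2ccccc2)cc1)O3 | intermediate
19 | 5,7-bis(benzyloxy)-3-{(2S)-5,7-bis(benzyloxy)-2-[4-(benzyloxy)phenyl]-3,4-dihydro-2H-chromen-6-yl}-2-[4-(benzyloxy)phenyl]-4H-chromen-4-one | O=c1c(-c2c(OCc3ccccc3)cc3c(c2OCc2ccccc2)CC[C@@H](c2ccc(OCc4ccccc4)cc2)O3)c(-c2ccc(OCc3ccccc3)cc2)oc2cc(OCc3ccccc3)cc(OCc3ccccc3)c12 | intermediate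
20 | 5,7-dihydroxy-3-[(2S)-5,7-dihydroxy-2-(4-hydroxyphenyl)-3,4-dihydro-2H-chromen-6-yl]-2-(4-hydroxyphenyl)-4H-chromen-4-one | O=c1c(-c2c(O)cc3c(c2O)CC[C@@H](c2ccc(O)cc2)O3)c(-c2ccc(O)cc2)oc2cc(O)cc(O)c12 | target

Total step count: 10 steps.
Longest linear sequence: 7 steps (steps 1, 2, 3, 4, 6, 9 and 10).

Steps most likely to fail

Step 6. The benzyl nucleophile may attack the benzylic carbon of the electron-rich oxirane, magnesium salts may rearrange the oxirane to an arylacetaldehyde before it is opened, Wurtz-type homocoupling may consume the benzylic bromide during Grignard formation, and the magnesium alkoxide may enter the copper cycle too slowly. The fallback gives up the one-flask union and makes the same two bonds in separate, known reactions. It sets out from 6: alkylation of the lithium enolate of 1-[4-(benzyloxy)phenyl]ethanone (CC(=O)c1ccc(OCc2ccccc2)cc1; LiN(iPr)2, THF, −78 → 0 °C) should give 3-[2,4-bis(benzyloxy)-3,6-dibromophenyl]-1-[4-(benzyloxy)phenyl]propan-1-one F1 and with it the C4–C3 bond. CBS reduction of the aryl ketone with (R)-2-methyl-CBS-oxazaborolidine and BH3·SMe2 should give (1S)-3-[2,4-bis(benzyloxy)-3,6-dibromophenyl]-1-[4-(benzyloxy)phenyl]propan-1-ol F2. Copper-catalysed intramolecular O-arylation (CuI, 3,4,7,8-tetramethyl-1,10-phenanthroline, Cs2CO3, toluene, 110 °C) should then close ring C at C8a and come back to the route at 12.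

Step 9. Transmetalation and reductive elimination at the tetra-ortho-substituted axis may be slow, so that protodemetalation of the arylzinc and reduction of the iodide win. The fallback replaces the zinc nucleophile made in the flask by an isolated boron nucleophile. It sets out from 12: bromine–lithium exchange (n-BuLi, THF, −78 °C) and trapping with 2-isopropoxy-4,4,5,5-tetramethyl-1,3,2-dioxaborolane should give 2-{(2S)-5,7-bis(benzyloxy)-2-[4-(benzyloxy)phenyl]-3,4-dihydro-2H-chromen-6-yl}-4,4,5,5-tetramethyl-1,3,2-dioxaborolane F3. After purification this would be joined to 16 in a Suzuki–Miyaura coupling (Pd(OAc)2, SPhos ligand, K3PO4, toluene/H2O, 90 °C), coming back to the route at 19.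

Step 8. The 3-lithiochromone may ring-open by β-elimination of the phenoxide to an ynone before it is trapped, and the poorly soluble tribenzyl ether may be deprotonated incompletely at −78 °C. The fallback abandons carbanion chemistry for oxidative electrophilic iodination of the enol-ether-like C3 position. It sets out from 14, which would be treated with I2 and (NH4)2Ce(NO3)6 in MeCN at 60 °C, and comes back to the route at 16; it makes no new compound (entry F0).

Further compounds
F1 | step 6 | 3-[2,4-bis(benzyloxy)-3,6-dibromophenyl]-1-[4-(benzyloxy)phenyl]propan-1-one | O=C(CCc1c(OCc2ccccc2)c(Br)c(OCc2ccccc2)cc1Br)c1ccc(OCc2ccccc2)cc1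
F2 | step 6 | (1S)-3-[2,4-bis(benzyloxy)-3,6-dibromophenyl]-1-[4-(benzyloxy)phenyl]propan-1-ol | Brc1cc(OCc2ccccc2)c(Br)c(OCc2ccccc2)c1CC[C@@H](c1ccc(OCc2ccccc2)cc1)O
F3 | step 9 | 2-{(2S)-5,7-bis(benzyloxy)-2-[4-(benzyloxy)phenyl]-3,4-dihydro-2H-chromen-6-yl}-4,4,5,5-tetramethyl-1,3,2-dioxaborolane | CC1(C)OB(OC1(C)C)c1c(OCc2ccccc2)cc3c(c1OCc1ccccc1)CC[C@@H](c1ccc(OCc2ccccc2)cc1)O3
F0 | step 8 | none | none
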